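**Retrosynthetic overview**

1. The target is (2R,3S)-fisetinidol-(4α→8)-(2R,3S)-fisetinidol (flavan numbering O1, C2, C3, C4, C4a, C5–C8, C8a). The last C–C bond made is the interflavan bond C4(upper)–C8(lower), by Friedel–Crafts coupling of a flavan-4-yl cation with a C6-brominated lower unit, followed by global hydrogenolysis.
2. Both partners are the same flavan at two oxidation levels of C4: the 4-(benzyloxycarbonylamino)flavan 15 is the electrophile as such, and it becomes the nucleophile 16 after ionic hydrogenation of C4–N to C4H2.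
3. This flavan comes from one catalytic asymmetric formal [4+2] (oxa-Povarov) reaction of the achiral diaryl acetal 11 with the (E)-enecarbamate 7. It makes C2–C3 and C4–C4a and sets C2 and C3. Ring order: rings A and B are bought, ring C of both units is closed in the key step, then the C4–C8 bond is made.
4. Enabling feature: ring C is the six-membered ring O1–C2–C3–C4–C4a–C8a fused to the resorcinol-type ring A. C2 carries O1 and the catechol ring B, so it is a well-stabilised O-aryl oxocarbenium carbon. C4a is ortho to O1 and para to the C7 oxygen, so it is the most nucleophilic ring carbon for closure onto C4. The C4 nitrogen and the C6 bromine are temporary and are removed again.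

Key step: step 5

Remark on the chemistry: the sense of induction of the chiral phosphoric acid in step 5 cannot be predicted with certainty; the (R)-acid is written, and its (S)-enantiomer is taken instead if the mirror-image adduct is formed.

**Route**

Step 1
Reactants: 1 benzyl alcohol; 2 methyl propiolate
Product: 3 methyl (2E)-3-(benzyloxy)prop-2-enoate
Conditions: DABCO (10 mol %), CH2Cl2, 0 °C → rt
Reagents that add atoms: none
Why: Amine-catalysed oxa-Michael addition of the alcohol to the ynoate, which should give the (E)-β-alkoxyacrylate as the thermodynamic isomer.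

Step 2
Reactants: 3 methyl (2E)-3-(benzyloxy)prop-2-enoate
Product: 4 (2E)-3-(benzyloxy)prop-2-enoic acid
Conditions: LiOH·H2O (2 equiv), THF/H2O, rt; then 1 M HCl, 0 °C, to pH 3
Reagents that add atoms: lithium hydroxide, [Li+].[OH-]
Why: Saponification of a methyl ester; the vinylogous carbonate is a deactivated enol ether and should survive brief cold acidification with its (E)-geometry intact.

Step 3
Reactants: 4 (2E)-3-(benzyloxy)prop-2-enoic acid; 1 benzyl alcohol
Product: 7 benzyl N-[(E)-2-(benzyloxy)ethenyl]carbamate, via acyl azide 5 (not isolated), via vinyl isocyanate 6 (not isolated)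
Conditions: DPPA (1.1 equiv), Et3N (1.2 equiv), toluene, 0 °C → rt; 85 °C; then 1 (1.5 equiv), 85 °C
Reagents that add atoms: diphenylphosphoryl azide, O=P(N=[N+]=[N-])(Oc1ccccc1)Oc1ccccc1
Why: Curtius rearrangement through the acyl azide and the isocyanate, which is trapped by benzyl alcohol; the migrating alkenyl carbon keeps its (E)-geometry.

Step 4
Reactants: 8 3,4-bis(benzyloxy)benzaldehyde; 9 3-(benzyloxy)phenol (2.2 equiv)
Product: 11 1,2-bis(benzyloxy)-4-{bis[3-(benzyloxy)phenoxy]methyl}benzene, via benzal chloride 10 (not isolated)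
Conditions: SOCl2 (1.5 equiv), DMF (cat.), CH2Cl2, 40 °C, evaporate; then 9, iPr2NEt (3 equiv), CH2Cl2, −20 °C → rt
Reagents that add atoms: none
Why: Deoxychlorination of the aldehyde to the benzal chloride followed by twofold SN1-type O-alkylation of the phenol under basic conditions (the known route to benzaldehyde diaryl acetals); the symmetric acetal is chosen because acid can later ionise it in one way only.

Step 5
Reactants: 11 1,2-bis(benzyloxy)-4-{bis[3-(benzyloxy)phenoxy]methyl}benzene; 7 benzyl N-[(E)-2-(benzyloxy)ethenyl]carbamate (1.5 equiv)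
Product: 14 benzyl N-[(2R,3S,4R)-3,7-bis(benzyloxy)-2-[3,4-bis(benzyloxy)phenyl]-3,4-dihydro-2H-chromen-4-yl]carbamate, via oxocarbenium ion 12 (not isolated), via N-acyliminium ion 13 (not isolated)
Conditions: (R)-3,3'-bis(2,4,6-triisopropylphenyl)-1,1'-binaphthyl-2,2'-diyl hydrogen phosphate (10 mol %), 4 Å molecular sieves, toluene, −40 °C → −10 °C
Reagents that add atoms: none
Why: Proposed new method: the chiral phosphoric acid protonates one aryloxy group of 11, phenol 9 leaves, and the O-aryl oxocarbenium ion 12 is held as a contact ion pair by the chiral phosphate, which also accepts a hydrogen bond from the N–H of 7; the carbon of 7 that is β to nitrogen (the one bearing OBn) then adds to C2 (C2–C3), and the N-acyliminium ion 13 so formed is trapped by C4a of ring A (C4–C4a). The closest known reactions are the Lewis-acid-promoted oxa-Povarov reaction of O-aryl oxocarbenium ions with alkenes and the chiral-phosphoric-acid-catalysed Povarov reaction of N-aryl imines with (E)-enecarbamates. Pyran ring C closes by a stepwise inverse-electron-demand [4+2] process whose second event is a 6-exo-trig Friedel–Crafts attack of the arene on the iminium carbon. C2 and C3 are set in the first C–C bond formation inside the chiral ion pair (catalyst control of the absolute sense); the 2,3-trans relation should follow from the (E)-geometry of 7 together with the endo placement of the phosphate-bound carbamate, and C4 should close trans to the C3 benzyloxy group under substrate control, its configuration being irrelevant because C4 is ionised later. The step needs regioselectivity within 7 (secured because the hydrogen-bonded carbamate nitrogen is a stronger π-donor than the ether oxygen), a single mode of ionisation (secured by the symmetric diaryl acetal, which can only give 12) and site selectivity on ring A (C4a is ortho to O1, para to the C7 oxygen and unhindered, whereas C8 lies between two oxygens).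

Step 6
Reactants: 14 benzyl N-[(2R,3S,4R)-3,7-bis(benzyloxy)-2-[3,4-bis(benzyloxy)phenyl]-3,4-dihydro-2H-chromen-4-yl]carbamate
Product: 15 benzyl N-[(2R,3S,4R)-3,7-bis(benzyloxy)-2-[3,4-bis(benzyloxy)phenyl]-6-bromo-3,4-dihydro-2H-chromen-4-yl]carbamate
Conditions: NBS (1.05 equiv), CH2Cl2, −78 °C → −20 °C
Reagents that add atoms: N-bromosuccinimide, O=C1CCC(=O)N1Br
Why: Electrophilic aromatic bromination, expected at C6 because it is para to O1, ortho to the C7 benzyloxy group and less hindered than C8, while the catechol-type ring B and the benzyl groups are far less activated.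

Step 7
Reactants: 15 benzyl N-[(2R,3S,4R)-3,7-bis(benzyloxy)-2-[3,4-bis(benzyloxy)phenyl]-6-bromo-3,4-dihydro-2H-chromen-4-yl]carbamate
Product: 16 (2R,3S)-3,7-bis(benzyloxy)-2-[3,4-bis(benzyloxy)phenyl]-6-bromo-3,4-dihydro-2H-chromene
Conditions: Et3SiH (5 equiv), CF3CO2H (10 equiv), CH2Cl2, −20 °C → 0 °C
Reagents that add atoms: none
Why: Ionic hydrogenation: acid ionises the C4–N bond of this 2,4-dioxygenated benzylic carbamate (as in the acidolysis of 2,4-dimethoxybenzyl carbamates) and the flavan-4-yl cation takes hydride from the silane, while C2 and C3 should stay untouched at low temperature.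

Step 8
Reactants: 15 benzyl N-[(2R,3S,4R)-3,7-bis(benzyloxy)-2-[3,4-bis(benzyloxy)phenyl]-6-bromo-3,4-dihydro-2H-chromen-4-yl]carbamate; 16 (2R,3S)-3,7-bis(benzyloxy)-2-[3,4-bis(benzyloxy)phenyl]-6-bromo-3,4-dihydro-2H-chromene (3 equiv)
Product: 17 (2R,3S,4S)-3,7-bis(benzyloxy)-4-[(2R,3S)-3,7-bis(benzyloxy)-2-[3,4-bis(benzyloxy)phenyl]-6-bromo-3,4-dihydro-2H-chromen-8-yl]-2-[3,4-bis(benzyloxy)phenyl]-6-bromo-3,4-dihydro-2H-chromene
Conditions: TMSOTf (0.3 equiv), CH2Cl2, −40 °C → −10 °C, 15 added slowly to 16
Reagents that add atoms: none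
Why: Acid-mediated Friedel–Crafts alkylation (flavan-4-yl cation coupling as in proanthocyanidin synthesis): the cation from 15 should be attacked by C8 of 16, the only activated free position of its ring A because C6 carries bromine, from the face anti to the C3 benzyloxy group, which sets the new 4S centre (3,4-trans).

Step 9
Reactants: 17 (2R,3S,4S)-3,7-bis(benzyloxy)-4-[(2R,3S)-3,7-bis(benzyloxy)-2-[3,4-bis(benzyloxy)phenyl]-6-bromo-3,4-dihydro-2H-chromen-8-yl]-2-[3,4-bis(benzyloxy)phenyl]-6-bromo-3,4-dihydro-2H-chromene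
Product: 18 (2R,3S,4S)-2-(3,4-dihydroxyphenyl)-4-[(2R,3S)-2-(3,4-dihydroxyphenyl)-3,7-dihydroxy-3,4-dihydro-2H-chromen-8-yl]-3,4-dihydro-2H-chromene-3,7-diol (CNP0189433.1)
Conditions: H2 (1 atm), Pd(OH)2 on carbon, Et3N (3 equiv), THF/MeOH, rt
Reagents that add atoms: none
Why: Catalytic hydrogenolysis should remove all eight benzyl ethers and, with base present to take up HBr, both aryl bromides (hydrodehalogenation) without touching the acid-labile interflavan bond or any stereocentre.

**Compound list**

1 | benzyl alcohol | OCc1ccccc1 | starting material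
2 | methyl propiolate | C#CC(=O)OC | starting material
3 | methyl (2E)-3-(benzyloxy)prop-2-enoate | COC(=O)/C=C/OCc1ccccc1 | intermediate
4 | (2E)-3-(benzyloxy)prop-2-enoic acid | OC(=O)/C=C/OCc1ccccc1 | intermediate
5 | (2E)-3-(benzyloxy)prop-2-enoyl azide | [N-]=[N+]=NC(=O)/C=C/OCc1ccccc1 | intermediate
6 | (E)-2-(benzyloxy)ethenyl isocyanate | O=C=N/C=C/OCc1ccccc1 | intermediate
7 | benzyl N-[(E)-2-(benzyloxy)ethenyl]carbamate | O=C(OCc1ccccc1)N/C=C/OCc1ccccc1 | intermediate
8 | 3,4-bis(benzyloxy)benzaldehyde | O=Cc1ccc(OCc2ccccc2)c(OCc2ccccc2)c1 | starting material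
9 | 3-(benzyloxy)phenol | Oc1cccc(OCc2ccccc2)c1 | starting material
10 | 1,2-bis(benzyloxy)-4-(dichloromethyl)benzene | ClC(Cl)c1ccc(OCc2ccccc2)c(OCc2ccccc2)c1 | intermediate
11 | 1,2-bis(benzyloxy)-4-{bis[3-(benzyloxy)phenoxy]methyl}benzene | C(Oc1cccc(OCc2ccccc2)c1)(Oc1cccc(OCc2ccccc2)c1)c1ccc(OCc2ccccc2)c(OCc2ccccc2)c1 | intermediate
12 | [3-(benzyloxy)phenyl]{[3,4-bis(benzyloxy)phenyl]methylidene}oxonium (O-aryl oxocarbenium ion, as its phosphate ion pair) | C(=[O+]c1cccc(OCc2ccccc2)c1)c1ccc(OCc2ccccc2)c(OCc2ccccc2)c1 | intermediate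
13 | N-(benzyloxycarbonyl)iminium ion of 2-(benzyloxy)-3-[3-(benzyloxy)phenoxy]-3-[3,4-bis(benzyloxy)phenyl]propanal (flavan numbering: C2 R, C3 S) | c1ccccc1COc1cccc(O[C@H](c2ccc(OCc3ccccc3)c(OCc3ccccc3)c2)[C@@H](OCc2ccccc2)C=[NH+]C(=O)OCc2ccccc2)c1 | intermediate
14 | benzyl N-[(2R,3S,4R)-3,7-bis(benzyloxy)-2-[3,4-bis(benzyloxy)phenyl]-3,4-dihydro-2H-chromen-4-yl]carbamate | c1ccccc1COc1ccc2c(c1)O[C@H](c1ccc(OCc3ccccc3)c(OCc3ccccc3)c1)[C@@H](OCc1ccccc1)[C@@H]2NC(=O)OCc1ccccc1 | intermediate
15 | benzyl N-[(2R,3S,4R)-3,7-bis(benzyloxy)-2-[3,4-bis(benzyloxy)phenyl]-6-bromo-3,4-dihydro-2H-chromen-4-yl]carbamate | Brc1cc2c(cc1OCc1ccccc1)O[C@H](c1ccc(OCc3ccccc3)c(OCc3ccccc3)c1)[C@@H](OCc1ccccc1)[C@@H]2NC(=O)OCc1ccccc1 | intermediate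
16 | (2R,3S)-3,7-bis(benzyloxy)-2-[3,4-bis(benzyloxy)phenyl]-6-bromo-3,4-dihydro-2H-chromene | Brc1cc2c(cc1OCc1ccccc1)O[C@H](c1ccc(OCc3ccccc3)c(OCc3ccccc3)c1)[C@@H](OCc1ccccc1)C2 | intermediate
17 | (2R,3S,4S)-3,7-bis(benzyloxy)-4-[(2R,3S)-3,7-bis(benzyloxy)-2-[3,4-bis(benzyloxy)phenyl]-6-bromo-3,4-dihydro-2H-chromen-8-yl]-2-[3,4-bis(benzyloxy)phenyl]-6-bromo-3,4-dihydro-2H-chromene | Brc1cc2c(cc1OCc1ccccc1)O[C@H](c1ccc(OCc3ccccc3)c(OCc3ccccc3)c1)[C@@H](OCc1ccccc1)[C@@H]2c1c(OCc3ccccc3)c(Br)cc2c1O[C@H](c1ccc(OCc3ccccc3)c(OCc3ccccc3)c1)[C@@H](OCc1ccccc1)C2 | intermediate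
18 | (2R,3S,4S)-2-(3,4-dihydroxyphenyl)-4-[(2R,3S)-2-(3,4-dihydroxyphenyl)-3,7-dihydroxy-3,4-dihydro-2H-chromen-8-yl]-3,4-dihydro-2H-chromene-3,7-diol | Oc1ccc2c(c1)O[C@H](c1ccc(O)c(O)c1)[C@@H](O)[C@@H]2c1c(O)ccc2c1O[C@H](c1ccc(O)c(O)c1)[C@@H](O)C2 | target

**Step count and risks**

Total step count: 9. Longest linear sequence: 8 steps (steps 1, 2, 3, 5, 6, 7, 8, 9).

Steps most likely to fail:

1. Step 5 (Proposed new method). What may go wrong: facial discrimination inside the ion pair may be insufficient (low enantioselectivity or low 2,3-trans selectivity), or the enecarbamate may be consumed by acid-induced oligomerisation before the diaryl acetal ionises. Fallback with known chemistry: it sets out from isocyanate 6 and acetal 11 and comes back to the route at 16 and at 17. Isocyanate 6 is trapped with (1R,2S,5R)-menthol instead of benzyl alcohol to give (1R,2S,5R)-menthyl N-[(E)-2-(benzyloxy)ethenyl]carbamate F1. The SnCl4-promoted oxa-Povarov reaction of F1 with 11 (SnCl4 20 mol %, CH2Cl2, −78 °C), a known reaction type run without catalyst control, should give the trans,trans adducts of both enantiomeric chroman series as diastereomers. Chromatography or crystallisation then separates the menthyl (2R,3S,4R)-carbamate adduct F2 (auxiliary-based resolution). Bromination as in step 6 gives the 6-bromo menthyl carbamate F3, which takes the place of 15 under the conditions of steps 7 and 8; the menthyl carbamate is the leaving group there, so no separate removal is needed.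

2. Step 8. What may go wrong: the cation from 15 may be captured by C8 of a second molecule of 15, or of product 17, faster than by the hindered, bromine-deactivated C8 of 16, which leads to self-condensation and oligomers. Fallback: it sets out from 15 and comes back at 18. Compound 15 is brominated once more at C8 (NBS, CH2Cl2, 0 °C) to give the 6,8-dibromo carbamate F4, which has no nucleophilic ring position left. Coupling of F4 with 16 under the conditions of step 8 gives the tribromo dimer F5, and the hydrogenolysis of step 9 removes the third bromine together with the other two and the benzyl groups to give 18.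

3. Step 4. What may go wrong: the electron-rich dichloride 10 may hydrolyse or self-condense before both chlorides are replaced, or the phenol may be alkylated at carbon instead of oxygen. Fallback: it sets out from 8 and comes back at 11. Aldehyde 8 is converted with trimethyl orthoformate (MeOH, TsOH cat., rt) into the stable 1,2-bis(benzyloxy)-4-(dimethoxymethyl)benzene F6. Transacetalisation of F6 with phenol 9 (pyridinium p-toluenesulfonate cat., toluene, methanol removed over 5 Å molecular sieves) should deliver 11 under equilibrium control without any halide intermediate.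

**Further compounds**

F1 | step 5 | (1R,2S,5R)-menthyl N-[(E)-2-(benzyloxy)ethenyl]carbamate | CC(C)[C@@H]1CC[C@@H](C)C[C@H]1OC(=O)N/C=C/OCc1ccccc1
F2 | step 5 | (1R,2S,5R)-menthyl N-[(2R,3S,4R)-3,7-bis(benzyloxy)-2-[3,4-bis(benzyloxy)phenyl]-3,4-dihydro-2H-chromen-4-yl]carbamate | c1ccccc1COc1ccc2c(c1)O[C@H](c1ccc(OCc3ccccc3)c(OCc3ccccc3)c1)[C@@H](OCc1ccccc1)[C@@H]2NC(=O)O[C@@H]1C[C@H](C)CC[C@H]1C(C)C
F3 | step 5 | (1R,2S,5R)-menthyl N-[(2R,3S,4R)-3,7-bis(benzyloxy)-2-[3,4-bis(benzyloxy)phenyl]-6-bromo-3,4-dihydro-2H-chromen-4-yl]carbamate | Brc1cc2c(cc1OCc1ccccc1)O[C@H](c1ccc(OCc3ccccc3)c(OCc3ccccc3)c1)[C@@H](OCc1ccccc1)[C@@H]2NC(=O)O[C@@H]1C[C@H](C)CC[C@H]1C(C)C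
F4 | step 8 | benzyl N-[(2R,3S,4R)-3,7-bis(benzyloxy)-2-[3,4-bis(benzyloxy)phenyl]-6,8-dibromo-3,4-dihydro-2H-chromen-4-yl]carbamate | Brc1cc2c(c(Br)c1OCc1ccccc1)O[C@H](c1ccc(OCc3ccccc3)c(OCc3ccccc3)c1)[C@@H](OCc1ccccc1)[C@@H]2NC(=O)OCc1ccccc1
F5 | step 8 | (2R,3S,4S)-3,7-bis(benzyloxy)-4-[(2R,3S)-3,7-bis(benzyloxy)-2-[3,4-bis(benzyloxy)phenyl]-6-bromo-3,4-dihydro-2H-chromen-8-yl]-2-[3,4-bis(benzyloxy)phenyl]-6,8-dibromo-3,4-dihydro-2H-chromene | Brc1cc2c(c(Br)c1OCc1ccccc1)O[C@H](c1ccc(OCc3ccccc3)c(OCc3ccccc3)c1)[C@@H](OCc1ccccc1)[C@@H]2c1c(OCc3ccccc3)c(Br)cc2c1O[C@H](c1ccc(OCc3ccccc3)c(OCc3ccccc3)c1)[C@@H](OCc1ccccc1)C2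
F6 | step 4 | 1,2-bis(benzyloxy)-4-(dimethoxymethyl)benzene | COC(OC)c1ccc(OCc2ccccc2)c(OCc2ccccc2)c1
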